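The tempting charge comes from counting protons, but free base binds a proton more weakly than nucleophile does, 1300 /M against 36000 /M, so a proton count comes out too low.

electrophile 0.10 M; protonated nucleophile 0.120 M; protic impurity 5.00 mM; time 20 min

    electrophile + nucleophile ⇌ acid set free + product (K1 = 1.1, k1 = 0.54 /M/s)
    nucleophile + acid set free ⇌ protonated nucleophile, settled at all times (K2 = 36000 /M)
    acid set free + free base ⇌ salt of the base (K3 = 1300 /M, k3 = 1.2 /M/s)
    2 nucleophile → homo dimer (k4 = 0.11 /M/s)
    electrophile + protic impurity → quenched substrate (k5 = 11 /M/s)

- the concentration of free base at which the part of the electrophile that has reacted at 20 min is just 70%, in M

- where a step has two of a species, its rate is k times that concentration squared, and two are used at each turn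
- the amount of free base is what is sought; it is there from the start
- run time (flask): 20 min

How much electrophile must pass through the substitution? Against the electrophile as charged, the protic impurity has a half-life near 0.630 s, much shorter than the run of 20 min. Its 5.00 mM is therefore counted as quenched substrate, and 0.0650 M must go the productive way.

What does each such turn cost? Follow one electrophile: the nucleophile it meets has given up a proton, the turn sets free a second, and both end on free base. With homo dimer left out of the count, that makes 0.130 M of salt of the base and leaves 0.0550 M of protonated nucleophile.

Is that charge enough? The sum of the steps is electrophile + protonated nucleophile + two free base ⇌ product + two salt of the base. Its net constant, the substitution constant times the square of the salt constant divided by the protonation constant, is 51.6 /M. It equals [product] times [salt of the base] squared, over [electrophile][protonated nucleophile] times [free base] squared. At balance with 70% used, it asks for [free base] of 0.114 M beside the salt. Free base and salt together give a lower bound on the charge, a floor of 0.244 M, about twice the salt itself. A flask that must reach the mark in 20 min needs more, and this reckoning stops at that floor without giving the margin.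

The forecast puts the charge at 0.32 M, within 0.27 M to 0.4 M, and calls this “a bench estimate rather than a full integration”.

The flask needs 0.308 M of free base, 1.26 times the floor. At that charge, the electrophile used climbs from 70% at 20 min to 75.4% at 60.0 min. By the same balance, the quotient of the net constant is 21.0 /M at the first of these times and 40.7 /M at the second, still less than the net constant of 51.6 /M.

(All constants come from no measurement; the result is computed.)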